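**Plan**

Rings: A = hydroxy ring whose ether O is para to its benzylic CH2; B = meta-linked ring; C = para-linked ring; D = hydroxy ring whose OH is para to its benzylic CH2.
1. Enabling feature: the Ar(A)–CH2–CH2–Ar(D) bridge is a diaryl ketone carbon plus one inserted carbon; both bridge carbons end as CH2, so it is immaterial which aryl ring shifts during the insertion.
2. Cuts, in retrosynthetic order: the two O–CH3 bonds; the C=O oxygen of a 20-membered aryl benzyl ketone; the two C–C bonds of one bridge carbon (back to the 19-membered A–CO–D ketone); the O–C(ring A) ether bond; the C(ring D)–C(=O) bond; the B–C bridge as a stilbene C=C; the O–C(ring C) ether bond.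
3. Forward: D–O–C ether, then the B–CH2CH2–C bridge, then ring A as a fluoro ketone, then the only ring closure (19-membered A–O–B etherification, activated by that ketone), growth to 20 members at the same carbonyl, deoxygenation, demethylation.
4. Stereochemistry: the target has no stereocentre; the stilbene geometry, the silyl-bearing carbon and the carbinol carbon met on the way are all erased.

Key step: step 7

Remark: the target is drawn without stereodescriptors, so the macrocycle is taken as conformationally mobile and achiral; the two methyl ethers are the only protecting groups and the ring B phenol is carried free.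

**Route**

Step 1
Reactants: 1 5-bromo-2-methoxyphenol; 2 4-fluorobenzaldehyde
Product: 3 4-(5-bromo-2-methoxyphenoxy)benzaldehyde
Conditions: K2CO3, DMF, 140 °C
Reagents that add atoms: none
Why: The para-formyl group activates the C–F bond of 2 toward the phenoxide of 1 (nucleophilic aromatic substitution, SNAr), and the electron-rich aryl bromide should stay untouched in the absence of a transition metal.

Step 2
Reactants: 4 3-(hydroxymethyl)phenol (3-hydroxybenzyl alcohol)
Product: 5 (3-hydroxybenzyl)triphenylphosphonium bromide
Conditions: PPh3·HBr, MeCN, reflux
Reagents that add atoms: triphenylphosphine hydrobromide, [Br-].[PH+](c1ccccc1)(c1ccccc1)c1ccccc1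
Why: HBr turns the benzylic alcohol into the benzylic bromide, which quaternizes PPh3 in the same pot (phosphonium salt formation from a benzylic alcohol); the meta phenol cannot form a quinone methide and needs no protection.

Step 3
Reactants: 5 (3-hydroxybenzyl)triphenylphosphonium bromide; 3 4-(5-bromo-2-methoxyphenoxy)benzaldehyde
Product: 7 3-{2-[4-(5-bromo-2-methoxyphenoxy)phenyl]ethenyl}phenol (E/Z mixture), via phenoxide ylide 6 (not isolated)
Conditions: KOtBu (2.2 equiv), THF, 0 °C to rt; then 1 M HCl
Reagents that add atoms: none
Why: Two equivalents of base should give the phenoxide ylide 6, which olefinates the non-enolizable aldehyde 3 (Wittig reaction); the E/Z mixture expected from a semi-stabilized benzylic ylide is of no consequence because step 4 saturates the double bond.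

Step 4
Reactants: 7 3-{2-[4-(5-bromo-2-methoxyphenoxy)phenyl]ethenyl}phenol (E/Z mixture)
Product: 8 3-{2-[4-(5-bromo-2-methoxyphenoxy)phenyl]ethyl}phenol
Conditions: TsNHNH2, NaOAc, THF/H2O, reflux
Reagents that add atoms: none
Why: Diimide released from the sulfonyl hydrazide transfers H2 to the stilbene in a concerted syn fashion (diimide reduction) and, unlike H2 over Pd/C, should leave the aryl bromide intact.

Step 5
Reactants: 8 3-{2-[4-(5-bromo-2-methoxyphenoxy)phenyl]ethyl}phenol; 9 4-fluoro-3-methoxybenzonitrile
Product: 12 (4-fluoro-3-methoxyphenyl)(3-{4-[2-(3-hydroxyphenyl)ethyl]phenoxy}-4-methoxyphenyl)methanone, via dilithio species 10 (not isolated), via N-lithio ketimine 11 (not isolated)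
Conditions: n-BuLi (2.1 equiv), THF, −78 °C; then 9, −78 to 0 °C; then 2 M HCl, rt
Reagents that add atoms: water, O
Why: The first equivalent of n-BuLi masks the phenol as its lithium phenoxide and the second effects bromine–lithium exchange; the aryllithium should add once to the nitrile (organolithium addition to a nitrile) because the N-lithio ketimine 11 accepts no second nucleophile, and aqueous acid hydrolyses it to the diaryl ketone with the fluorine in place.

Step 6
Reactants: 12 (4-fluoro-3-methoxyphenyl)(3-{4-[2-(3-hydroxyphenyl)ethyl]phenoxy}-4-methoxyphenyl)methanone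
Product: 13 19-membered macrocyclic diaryl ketone (A–CO–D carbonyl; A–O–B and C–O–D ethers; B–CH2CH2–C bridge; OMe on rings A and D)
Conditions: Cs2CO3 (3 equiv), DMSO, 110 °C, slow addition to a final concentration of 0.003 M
Reagents that add atoms: none
Why: The caesium phenoxide of ring B should displace the fluoride that sits para to the diaryl ketone carbonyl on ring A (intramolecular SNAr of the kind used to make aryl ether ketones), with high dilution favouring the 19-membered ring over oligomers.

Step 7
Reactants: 13 19-membered macrocyclic diaryl ketone
Product: 15 20-membered macrocyclic aryl benzyl ketone (ring A–C(=O)–CH2–ring D), via α-trimethylsilyl ketone 14 (not isolated)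
Conditions: TMSCHN2 (3 equiv, slow addition), BF3·OEt2 (1.5 equiv), CH2Cl2, −20 °C to rt; then 1 M HCl, THF, rt
Reagents that add atoms: trimethylsilyldiazomethane, C[Si](C)(C)C=[N+]=[N-]
Why: BF3 binds the carbonyl oxygen of 13, the nucleophilic diazo carbon adds to the carbonyl carbon (first new C–C bond), and the resulting β-oxido diazonium species collapses by a 1,2-aryl shift with loss of N2 (second new C–C bond) to the α-silyl ketone 14, which the acidic work-up protodesilylates. The closest known reaction type is the Lewis-acid-promoted Tiffeneau–Demjanov-type homologation of ketones with TMSCHN2, established for expanding bridged cyclic diaryl ketones of the dibenzosuberenone kind to their aryl benzyl ketone homologues. No ring is closed: the existing 19-membered ring becomes 20-membered by migration of one of its own ring bonds, so a second macrocyclization is avoided. No stereocentre remains, because the silyl-bearing carbon of 14 is racemic and becomes CH2 on desilylation. The step needs single insertion, which the silicon secures: it stays on the inserted carbon, so the primary product is a bulky α-silyl ketone (or the silyl enol ether formed from it by 1,3-shift), and neither should accept a second diazo carbon even though the free aryl benzyl ketone is more electrophilic than 13. The migrating group needs no control, since the anisyl-type ring D (OMe para to C=O) is the better migrator and the isomeric ketone from a ring A shift would give the same bridge in step 8.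

Step 8
Reactants: 15 20-membered macrocyclic aryl benzyl ketone
Product: 17 O,O'-dimethyl ether of the target, via benzylic alcohol 16 (not isolated)
Conditions: Et3SiH (5 equiv), CF3CO2H, CH2Cl2, rt to 40 °C
Reagents that add atoms: none
Why: Hydride transfer to the protonated aryl ketone, ionization of the benzylic alcohol 16 to a cation stabilized by the para-aryloxy group of ring A, and a second hydride transfer should give the methylene (ionic hydrogenation); any stilbene formed by elimination is reduced by the same mechanism.

Step 9
Reactants: 17 O,O'-dimethyl ether of the target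
Product: 19 target CNP0329842.0, via bis(dibromoboryl) ether 18 (not isolated)
Conditions: BBr3 (6 equiv), CH2Cl2, −78 °C to rt; then H2O
Reagents that add atoms: none
Why: BBr3 coordinates each methoxy oxygen and bromide removes the methyl group (Lewis-acid cleavage of aryl methyl ethers), whereas the diaryl ether oxygens offer no sp3 carbon for attack, so hydrolysis of 18 on work-up should release the two phenols.

**Compound list**

1 | 5-bromo-2-methoxyphenol | COc1ccc(Br)cc1O | starting material
2 | 4-fluorobenzaldehyde | O=Cc1ccc(F)cc1 | starting material
3 | 4-(5-bromo-2-methoxyphenoxy)benzaldehyde | COc1ccc(Br)cc1Oc1ccc(C=O)cc1 | intermediate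
4 | 3-(hydroxymethyl)phenol (3-hydroxybenzyl alcohol) | OCc1cccc(O)c1 | starting material
5 | (3-hydroxybenzyl)triphenylphosphonium bromide | [Br-].Oc1cccc(C[P+](c2ccccc2)(c2ccccc2)c2ccccc2)c1 | intermediate
6 | phenoxide ylide, potassium 3-[(triphenylphosphoranylidene)methyl]phenoxide, formed in the flask in step 3 | [K+].[O-]c1cccc(C=P(c2ccccc2)(c2ccccc2)c2ccccc2)c1 | intermediate
7 | 3-{2-[4-(5-bromo-2-methoxyphenoxy)phenyl]ethenyl}phenol, E/Z mixture, double-bond geometry not defined | COc1ccc(Br)cc1Oc1ccc(C=Cc2cccc(O)c2)cc1 | intermediate
8 | 3-{2-[4-(5-bromo-2-methoxyphenoxy)phenyl]ethyl}phenol | COc1ccc(Br)cc1Oc1ccc(CCc2cccc(O)c2)cc1 | intermediate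
9 | 4-fluoro-3-methoxybenzonitrile | COc1cc(C#N)ccc1F | starting material
10 | dilithio species, lithium 3-{2-[4-(5-lithio-2-methoxyphenoxy)phenyl]ethyl}phenoxide, formed in the flask in step 5 | [Li]c1ccc(OC)c(Oc2ccc(CCc3cccc(O[Li])c3)cc2)c1 | intermediate
11 | N-lithio ketimine of 12 with the ring B oxygen as lithium phenoxide, formed in the flask in step 5 | COc1cc(ccc1F)C(=N[Li])c1ccc(OC)c(Oc2ccc(CCc3cccc(O[Li])c3)cc2)c1 | intermediate
12 | (4-fluoro-3-methoxyphenyl)(3-{4-[2-(3-hydroxyphenyl)ethyl]phenoxy}-4-methoxyphenyl)methanone | COc1cc(ccc1F)C(=O)c1ccc(OC)c(Oc2ccc(CCc3cccc(O)c3)cc2)c1 | intermediate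
13 | 19-membered macrocyclic diaryl ketone: rings A and D joined by C=O; ring A bears the ether O to ring B para to the carbonyl and OMe ortho to that O; ring B meta-linked to the CH2CH2 bridge; ring C para-linked between the bridge and the ether O to ring D; ring D bears OMe para to the carbonyl and ortho to its ether O | COc1cc2ccc1Oc1cccc(c1)CCc1ccc(cc1)Oc1cc(ccc1OC)C2=O | intermediate
14 | α-trimethylsilyl ketone of 15, silicon on the inserted carbon between C=O and ring D, racemic, formed in the flask in step 7 | COc1cc2ccc1Oc1cccc(c1)CCc1ccc(cc1)Oc1cc(ccc1OC)C([Si](C)(C)C)C2=O | intermediate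
15 | 20-membered macrocyclic aryl benzyl ketone: as 13 but with ring A–C(=O)–CH2–ring D | COc1cc2ccc1Oc1cccc(c1)CCc1ccc(cc1)Oc1cc(ccc1OC)CC2=O | intermediate
16 | benzylic alcohol from 15, ring A–CH(OH)–CH2–ring D, racemic, formed in the flask in step 8 | COc1cc2ccc1Oc1cccc(c1)CCc1ccc(cc1)Oc1cc(ccc1OC)CC2O | intermediate
17 | O,O'-dimethyl ether of the target: 20-membered macrocycle with ring A–CH2CH2–ring D bridge and both phenols as OMe | COc1cc2ccc1Oc1cccc(c1)CCc1ccc(cc1)Oc1cc(ccc1OC)CC2 | intermediate
18 | bis(dibromoboryl) ether of the target, both phenol oxygens as O–BBr2, formed in the flask in step 9 | BrB(Br)Oc1cc2ccc1Oc1cccc(c1)CCc1ccc(cc1)Oc1cc(ccc1OB(Br)Br)CC2 | intermediate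
19 | CNP0329842.0: 20-membered bis(bibenzyl) macrocycle A–O–B–CH2CH2–C–O–D–CH2CH2–A with OH on ring A ortho to its ether O and OH on ring D ortho to its ether O and para to its CH2; no stereocentre | Oc1cc2ccc1Oc1cccc(c1)CCc1ccc(cc1)Oc1cc(ccc1O)CC2 | target

**Step count and risks**

Total steps: 9. Longest linear sequence: 8 steps (steps 1, 3, 4, 5, 6, 7, 8 and 9 from 1 and 2); step 2 is a one-step branch from 4.

Most likely to fail:

1. Step 7. The carbonyl of 13 is flanked by two donor-substituted rings, so addition of the diazo carbon may be slower than Lewis-acid-induced decomposition of TMSCHN2. The adduct may also close to an oxirane and rearrange to a diarylacetaldehyde without ring growth. The fallback keeps the one-carbon insertion with aryl shift but does it in two known operations. It sets out from 13, which is methylenated with Ph3P=CH2 (from methyltriphenylphosphonium bromide and KOtBu, THF, reflux) to the exocyclic 1,1-diarylethene macrocycle F1. Treatment of this with the trivalent iodine reagent PhI(OH)OTs in 95% MeOH at rt should induce the oxidative 1,2-aryl shift known for 1,1-diarylalkenes and return to the route at 15.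

2. Step 6. The C–F bond is activated only by a carbonyl that is itself attenuated by the para-methoxy ring D, and it carries an ortho methoxy group, so substitution may be slow enough for intermolecular oligomerization to win at the temperature required. The fallback replaces the SNAr ring closure by a copper-catalysed Ullmann macro-etherification of a bromide. It sets out from 8, which is converted as in step 5 to the dilithio species 10 and added at −78 °C to 4-bromo-3-methoxybenzaldehyde to give the bromo diaryl carbinol F2. Oxidation with MnO2 in CH2Cl2 gives the bromo ketone F3, and CuI with N,N-dimethylglycine and Cs2CO3 in dioxane at 100 °C under high dilution should close the A–O–B ether and return to the route at 13.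

3. Step 5. The dilithio species may aggregate or precipitate, so that exchange is incomplete, and the aryllithium may attack the fluorinated carbon of 9 in competition with the nitrile. The fallback uses a protected phenol and an aldehyde electrophile. It sets out from 8, which is silylated (TIPSCl, imidazole, DMF) to the triisopropylsilyl ether F4. Bromine–lithium exchange (n-BuLi, THF, −78 °C) and addition to 4-fluoro-3-methoxybenzaldehyde give the diaryl carbinol F5, MnO2 oxidation gives the silyl-protected fluoro ketone F6, and Bu4NF in THF at 0 °C removes the silyl group and returns to the route at 12.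

**Further compounds**

F1 | step 7 | 19-membered macrocyclic 1,1-diarylethene (13 with C=CH2 in place of C=O) | COc1cc2ccc1Oc1cccc(c1)CCc1ccc(cc1)Oc1cc(ccc1OC)C2=C
F2 | step 6 | (4-bromo-3-methoxyphenyl)(3-{4-[2-(3-hydroxyphenyl)ethyl]phenoxy}-4-methoxyphenyl)methanol, racemic | COc1cc(ccc1Br)C(O)c1ccc(OC)c(Oc2ccc(CCc3cccc(O)c3)cc2)c1
F3 | step 6 | (4-bromo-3-methoxyphenyl)(3-{4-[2-(3-hydroxyphenyl)ethyl]phenoxy}-4-methoxyphenyl)methanone | COc1cc(ccc1Br)C(=O)c1ccc(OC)c(Oc2ccc(CCc3cccc(O)c3)cc2)c1
F4 | step 5 | triisopropylsilyl ether of 8 | COc1ccc(Br)cc1Oc1ccc(CCc2cccc(O[Si](C(C)C)(C(C)C)C(C)C)c2)cc1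
F5 | step 5 | (4-fluoro-3-methoxyphenyl)[4-methoxy-3-(4-{2-[3-(triisopropylsilyloxy)phenyl]ethyl}phenoxy)phenyl]methanol, racemic | COc1cc(ccc1F)C(O)c1ccc(OC)c(Oc2ccc(CCc3cccc(O[Si](C(C)C)(C(C)C)C(C)C)c3)cc2)c1
F6 | step 5 | triisopropylsilyl ether of 12 | COc1cc(ccc1F)C(=O)c1ccc(OC)c(Oc2ccc(CCc3cccc(O[Si](C(C)C)(C(C)C)C(C)C)c3)cc2)c1
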